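**Retrosynthetic overview**

1. Dioxane ring numbering: O1, C2 (bears CH2OH), C3 (bears the 4-hydroxy-3,5-dimethoxyphenyl ring), O4; the styryl group sits on C6, para to O1. The target is opened at the O4–C3 bond, giving a ring-open tetraphenol with one stereocenter (C2) and no oxygen or leaving group on the benzylic carbon.
2. Enabling feature: the free 4-OH of the 4-hydroxy-3,5-dimethoxyphenyl ring is para to C3. Two-electron oxidation turns that ring plus C3 into a p-quinone methide whose methide carbon is C3, and the phenol that becomes O4 adds to it. The resulting O4–C3 bond is a p-hydroxybenzyl aryl ether and can reopen, so the trans isomer is also the thermodynamic sink.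
3. The ring-open tetraphenol comes from one acid deprotection of an E-stilbene, made by Horner–Wadsworth–Emmons olefination of an aryl aldehyde with a 3,5-bis(methoxymethoxy)benzylphosphonate.
4. The aldehyde comes from SNAr of a secondary alkoxide on 4-fluoro-3-(methoxymethoxy)benzaldehyde, which fixes the oxygen para to the future styryl carbon on C2 with retention. The alcohol comes from an aryl Grignard reagent and (S)-trityl glycidyl ether, the only source of chirality.
5. Ring order: the three benzene rings are bought. The 1,4-dioxane ring is the only ring closed in the synthesis, and it is closed last.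

Key step: step 11

Remark on the chemistry: compounds 1, 3, 6 and 9 are taken as purchased, and the resorcinol and stilbene units are assumed to tolerate one equivalent of Ag2O, as phenols of these types do in silver oxide phenol couplings.

**Step 1**
Reactants: 1 4-bromo-2,6-dimethoxyphenol
Product: 2 5-bromo-1,3-dimethoxy-2-(methoxymethoxy)benzene
Conditions: NaH, MOMCl, DMF, 0 °C to rt
Reagents that add atoms: chloromethyl methyl ether (MOMCl), COCCl
Why: Williamson etherification of the sodium phenoxide with the reactive α-chloro ether should be fast even for this 2,6-disubstituted phenol, and the MOM acetal is inert to the organomagnesium, alkoxide and phosphonate-anion steps that follow.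

**Step 2**
Reactants: 2 5-bromo-1,3-dimethoxy-2-(methoxymethoxy)benzene; 3 (S)-trityl glycidyl ether, (2S)-2-[(triphenylmethoxy)methyl]oxirane
Product: 5 (2S)-1-[3,5-dimethoxy-4-(methoxymethoxy)phenyl]-3-(triphenylmethoxy)propan-2-ol, via arylmagnesium bromide 4 (not isolated)
Conditions: Mg, THF, 45 °C; then CuI (10 mol %), 3, THF, −30 to 0 °C; then H2O
Reagents that add atoms: none
Why: Grignard formation followed by copper-catalysed epoxide opening is an SN2 attack at the unhindered CH2 terminus, so no bond to the stereocenter is broken and the S configuration of 3 is carried unchanged into 5 (no new stereocenter is made).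

**Step 3**
Reactants: 6 4-fluoro-3-hydroxybenzaldehyde
Product: 7 4-fluoro-3-(methoxymethoxy)benzaldehyde
Conditions: NaH, MOMCl, THF, 0 °C
Reagents that add atoms: chloromethyl methyl ether (MOMCl), COCCl
Why: Williamson etherification of the phenoxide masks the oxygen that will later be O4 as a base-stable acetal, leaving the fluorine as the only leaving group on the ring.

**Step 4**
Reactants: 5 (2S)-1-[3,5-dimethoxy-4-(methoxymethoxy)phenyl]-3-(triphenylmethoxy)propan-2-ol; 7 4-fluoro-3-(methoxymethoxy)benzaldehyde
Product: 8 4-{[(2S)-1-[3,5-dimethoxy-4-(methoxymethoxy)phenyl]-3-(triphenylmethoxy)propan-2-yl]oxy}-3-(methoxymethoxy)benzaldehyde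
Conditions: NaH, DMF, 0 °C; then 7, 0 °C to rt
Reagents that add atoms: none
Why: Nucleophilic aromatic substitution (addition–elimination through a Meisenheimer adduct) at the C–F carbon para to the formyl group uses the alkoxide oxygen as nucleophile, so the stereocenter keeps its configuration, the trityl ether cannot migrate as a silyl ether would, and the position of the fluorine decides that the oxygen para to the future styryl carbon is the one bound to C2.

**Step 5**
Reactants: 9 methyl 3,5-dihydroxybenzoate
Product: 10 methyl 3,5-bis(methoxymethoxy)benzoate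
Conditions: NaH, MOMCl, DMF, 0 °C to rt
Reagents that add atoms: chloromethyl methyl ether (MOMCl), COCCl
Why: Twofold Williamson etherification of the bis-phenoxide leaves the methyl ester untouched.

**Step 6**
Reactants: 10 methyl 3,5-bis(methoxymethoxy)benzoate
Product: 11 [3,5-bis(methoxymethoxy)phenyl]methanol
Conditions: LiAlH4, THF, 0 °C; then H2O
Reagents that add atoms: none
Why: Hydride reduction of the ester with LiAlH4 should give the benzylic alcohol, and acetals are inert to hydride.

**Step 7**
Reactants: 11 [3,5-bis(methoxymethoxy)phenyl]methanol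
Product: 12 1-(bromomethyl)-3,5-bis(methoxymethoxy)benzene
Conditions: CBr4, PPh3, CH2Cl2, 0 °C
Reagents that add atoms: carbon tetrabromide, BrC(Br)(Br)Br
Why: Appel bromination displaces the alkoxyphosphonium ion of the primary benzylic alcohol with bromide under neutral conditions that should spare the acid-labile MOM ethers.

**Step 8**
Reactants: 12 1-(bromomethyl)-3,5-bis(methoxymethoxy)benzene
Product: 13 diethyl {[3,5-bis(methoxymethoxy)phenyl]methyl}phosphonate
Conditions: P(OEt)3 (neat), 130 °C
Reagents that add atoms: triethyl phosphite, CCOP(OCC)OCC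
Why: Michaelis–Arbuzov reaction, in which phosphorus attacks the benzylic bromide (SN2) and bromide dealkylates the phosphonium ion, should give the phosphonate without acid or base.

**Step 9**
Reactants: 8 4-{[(2S)-1-[3,5-dimethoxy-4-(methoxymethoxy)phenyl]-3-(triphenylmethoxy)propan-2-yl]oxy}-3-(methoxymethoxy)benzaldehyde; 13 diethyl {[3,5-bis(methoxymethoxy)phenyl]methyl}phosphonate
Product: 14 1-{(E)-2-[3,5-bis(methoxymethoxy)phenyl]ethenyl}-4-{[(2S)-1-[3,5-dimethoxy-4-(methoxymethoxy)phenyl]-3-(triphenylmethoxy)propan-2-yl]oxy}-3-(methoxymethoxy)benzene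
Conditions: NaH, 15-crown-5 (cat.), THF, 0 °C; then 8, 0 °C to rt
Reagents that add atoms: none
Why: Horner–Wadsworth–Emmons olefination, with reversible addition of the benzylic phosphonate anion to the aryl aldehyde and elimination from the more stable adduct, should give the E-stilbene, and the stereocenter carries no acidic hydrogen and is untouched.

**Step 10**
Reactants: 14 the fully protected E-stilbene
Product: 15 5-[(E)-2-(3-hydroxy-4-{[(2S)-1-hydroxy-3-(4-hydroxy-3,5-dimethoxyphenyl)propan-2-yl]oxy}phenyl)ethenyl]benzene-1,3-diol
Conditions: HCl (1.25 M in MeOH), MeOH/THF, 40 °C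
Reagents that add atoms: none
Why: Acid-catalysed acetal exchange of the four MOM ethers and SN1 methanolysis of the trityl ether should free all five hydroxyls at once, and because 14 has no benzylic oxygen no benzylic cation or quinone methide can form, so the secondary alkyl aryl ether, the stereocenter and the E-alkene should survive.

**Step 11**
Reactants: 15 5-[(E)-2-(3-hydroxy-4-{[(2S)-1-hydroxy-3-(4-hydroxy-3,5-dimethoxyphenyl)propan-2-yl]oxy}phenyl)ethenyl]benzene-1,3-diol
Product: 17 target, via p-quinone methide 16 (not isolated)
Conditions: Ag2O (1.1 equiv), acetone/benzene 1:2 (5 mM), rt, dark, N2; filter through Celite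
Reagents that add atoms: none
Why: Ag2O (monovalent silver, a one-electron oxidant) should oxidise the most electron-rich phenol, the 4-alkyl-2,6-dimethoxyphenol, to its phenoxyl radical, and loss of a second electron and of the benzylic proton (or disproportionation of two radicals) gives p-quinone methide 16, whose exocyclic methide carbon is then attacked by the phenol OH ortho to the ether oxygen, rearomatising the dimethoxyphenol ring. The closest known reaction types are the Ag2O oxidation of 4-alkyl-2,6-dimethoxyphenols to p-quinone methides, the DDQ-mediated oxidative cyclisation of 1-(2-hydroxyphenyl)-3-(4-hydroxyphenyl)propanes to flavans, and the quinone methide ring closure that ends silver-mediated oxidative couplings of catechols with 4-hydroxycinnamyl alcohols to benzodioxane neolignans; 16 is the intermediate such a coupling would pass through, but here it arises as one regioisomer and one enantiomer. The 1,4-dioxane ring is closed by a 6-exo-trig oxa-1,6-conjugate addition that forms the O4–C3 bond. The new stereocenter C3 is controlled by the existing C2 stereocenter (1,2-induction): in the chair-like transition state the CH2OH group and the quinonoid ring should both sit pseudo-equatorial, giving the trans (2R,3R) isomer, and because the new bond is a p-hydroxybenzyl aryl ether that can reopen to 16, any cis isomer should be able to drain to the more stable diequatorial trans isomer while C2 is never touched. The step needs chemoselective oxidation of one phenol out of four, which the two ortho methoxy groups and the para alkyl group secure by giving that phenol the lowest oxidation potential and blocking ring coupling of its radical, while the resorcinol hydroxyls are meta to the alkene and cannot give a quinone methide and the nucleophilic phenol sits on the less electron-rich ring. Regiochemistry cannot drift, because the O1–C2 bond was fixed in step 4 and the only other internal nucleophile, the CH2OH group, could only close a four-membered ring.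

**Compound list**

1 | 4-bromo-2,6-dimethoxyphenol | COc1cc(Br)cc(OC)c1O | starting material
2 | 5-bromo-1,3-dimethoxy-2-(methoxymethoxy)benzene | COCOc1c(OC)cc(Br)cc1OC | intermediate
3 | (S)-trityl glycidyl ether, (2S)-2-[(triphenylmethoxy)methyl]oxirane | C1O[C@@H]1COC(c2ccccc2)(c2ccccc2)c2ccccc2 | starting material
4 | [3,5-dimethoxy-4-(methoxymethoxy)phenyl]magnesium bromide (formed in the flask, not isolated) | COCOc1c(OC)cc([Mg]Br)cc1OC | intermediate
5 | (2S)-1-[3,5-dimethoxy-4-(methoxymethoxy)phenyl]-3-(triphenylmethoxy)propan-2-ol | COCOc1c(OC)cc(C[C@H](O)COC(c2ccccc2)(c2ccccc2)c2ccccc2)cc1OC | intermediate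
6 | 4-fluoro-3-hydroxybenzaldehyde | O=Cc1ccc(F)c(O)c1 | starting material
7 | 4-fluoro-3-(methoxymethoxy)benzaldehyde | COCOc1cc(C=O)ccc1F | intermediate
8 | 4-{[(2S)-1-[3,5-dimethoxy-4-(methoxymethoxy)phenyl]-3-(triphenylmethoxy)propan-2-yl]oxy}-3-(methoxymethoxy)benzaldehyde | COCOc1cc(C=O)ccc1O[C@@H](Cc2cc(OC)c(OCOC)c(OC)c2)COC(c3ccccc3)(c3ccccc3)c3ccccc3 | intermediate
9 | methyl 3,5-dihydroxybenzoate | COC(=O)c1cc(O)cc(O)c1 | starting material
10 | methyl 3,5-bis(methoxymethoxy)benzoate | COCOc1cc(OCOC)cc(C(=O)OC)c1 | intermediate
11 | [3,5-bis(methoxymethoxy)phenyl]methanol | COCOc1cc(CO)cc(OCOC)c1 | intermediate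
12 | 1-(bromomethyl)-3,5-bis(methoxymethoxy)benzene | COCOc1cc(CBr)cc(OCOC)c1 | intermediate
13 | diethyl {[3,5-bis(methoxymethoxy)phenyl]methyl}phosphonate | CCOP(=O)(Cc1cc(OCOC)cc(OCOC)c1)OCC | intermediate
14 | 1-{(E)-2-[3,5-bis(methoxymethoxy)phenyl]ethenyl}-4-{[(2S)-1-[3,5-dimethoxy-4-(methoxymethoxy)phenyl]-3-(triphenylmethoxy)propan-2-yl]oxy}-3-(methoxymethoxy)benzene | COCOc1cc(/C=C/c2ccc(O[C@@H](Cc3cc(OC)c(OCOC)c(OC)c3)COC(c4ccccc4)(c4ccccc4)c4ccccc4)c(OCOC)c2)cc(OCOC)c1 | intermediate
15 | 5-[(E)-2-(3-hydroxy-4-{[(2S)-1-hydroxy-3-(4-hydroxy-3,5-dimethoxyphenyl)propan-2-yl]oxy}phenyl)ethenyl]benzene-1,3-diol | Oc1cc(O)cc(/C=C/c2ccc(O[C@@H](Cc3cc(OC)c(O)c(OC)c3)CO)c(O)c2)c1 | intermediate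
16 | 4-[(2S)-2-{4-[(E)-2-(3,5-dihydroxyphenyl)ethenyl]-2-hydroxyphenoxy}-3-hydroxypropylidene]-2,6-dimethoxycyclohexa-2,5-dien-1-one (p-quinone methide, formed in the flask, not isolated) | COC1=CC(=C[C@@H](CO)Oc2ccc(/C=C/c3cc(O)cc(O)c3)cc2O)C=C(OC)C1=O | intermediate
17 | 5-[(E)-2-[(2R,3R)-3-(4-hydroxy-3,5-dimethoxyphenyl)-2-(hydroxymethyl)-2,3-dihydro-1,4-benzodioxin-6-yl]ethenyl]benzene-1,3-diol | COc1cc([C@H]2Oc3cc(/C=C/c4cc(O)cc(O)c4)ccc3O[C@@H]2CO)cc(OC)c1O | target

**Step count and risks**

Total step count: 11. Longest linear sequence: 7 steps (9 to 17 through steps 5 to 11); the chain from 1 is 6 steps.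

Steps most likely to fail:

1. Step 11 (oxidative ring closure). The oxidation may not stay at the dimethoxyphenol: phenoxyl radicals of the hydroxystilbene half may couple to oligomers, the product phenol may be oxidised further, or the quinone methide may isomerise to an enol ether before the ring closes. The fallback sets out from 8 and comes back at 17, and closes the ring before the oxidisable stilbene–resorcinol unit exists. Methanolic HCl at 40 °C (aqueous work-up to return any dimethyl acetal to the aldehyde) removes both MOM groups and the trityl group of 8 to give 3-hydroxy-4-{[(2S)-1-hydroxy-3-(4-hydroxy-3,5-dimethoxyphenyl)propan-2-yl]oxy}benzaldehyde F1. Its only electron-rich phenol is the dimethoxyphenol, the other one sitting on a formyl-deactivated ring, so Ag2O in acetone/benzene should close the ring cleanly to (2R,3R)-3-(4-hydroxy-3,5-dimethoxyphenyl)-2-(hydroxymethyl)-2,3-dihydro-1,4-benzodioxine-6-carbaldehyde F2. Horner–Wadsworth–Emmons olefination with 13 (NaH in excess to cover the phenol and the alcohol, THF/DMF, 0 °C) should then give the target's bis(methoxymethyl) ether F3, and methanolic HCl at rt frees the resorcinol to give 17. If the benzylic ether ionises under the acid, it should reclose to the trans isomer.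

2. Step 4 (SNAr etherification). The addition–elimination may stall because the nucleophile is a hindered secondary alkoxide and the fluoroarene is activated by only one para-formyl group and carries an ortho alkoxy group; the alkoxide may instead add to the aldehyde and start hydride-transfer side reactions. The fallback sets out from 2 (through Grignard reagent 4) and from 7, comes back at 8, and makes the C(sp3)–O bond with inversion instead of the aryl–O bond. Reagent 4 opens the purchased enantiomeric epoxide, (R)-trityl glycidyl ether F4, under the conditions of step 2 to give (2R)-1-[3,5-dimethoxy-4-(methoxymethoxy)phenyl]-3-(triphenylmethoxy)propan-2-ol F5. Aldehyde 7 is converted with NaH and 2-(methylsulfonyl)ethanol in DMF (SNAr, then loss of methyl vinyl sulfone) into 4-hydroxy-3-(methoxymethoxy)benzaldehyde F6. A Mitsunobu reaction of F5 with the acidic phenol F6 (PPh3, diisopropyl azodicarboxylate, toluene, 0 °C to rt) should then give 8 with clean inversion from R to S.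

3. Step 10 (global deprotection). The electrophiles set free in the acid (formaldehyde equivalents, trityl cation) may attack the resorcinol and dimethoxyphenol rings, and the acid may isomerise or oligomerise the electron-rich stilbene. The fallback sets out from 8 and comes back at 15, so that acid never meets the stilbene or the resorcinol. The acid-labile groups are removed at the aldehyde stage to give 3-hydroxy-4-{[(2S)-1-hydroxy-3-(4-hydroxy-3,5-dimethoxyphenyl)propan-2-yl]oxy}benzaldehyde F1, made as in the fallback for step 11. Wittig methylenation with an excess of Ph3P=CH2 (from methyltriphenylphosphonium bromide and KOtBu, THF) gives 5-ethenyl-2-{[(2S)-1-hydroxy-3-(4-hydroxy-3,5-dimethoxyphenyl)propan-2-yl]oxy}phenol F7. A Mizoroki–Heck coupling of F7 with unprotected 5-iodobenzene-1,3-diol (Pd(OAc)2, K2CO3, Bu4NBr, DMF, 80 °C) should then give the E-stilbene 15 directly.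

**Further compounds**

F1 | step 11 | 3-hydroxy-4-{[(2S)-1-hydroxy-3-(4-hydroxy-3,5-dimethoxyphenyl)propan-2-yl]oxy}benzaldehyde | O=Cc1ccc(O[C@@H](Cc2cc(OC)c(O)c(OC)c2)CO)c(O)c1
F2 | step 11 | (2R,3R)-3-(4-hydroxy-3,5-dimethoxyphenyl)-2-(hydroxymethyl)-2,3-dihydro-1,4-benzodioxine-6-carbaldehyde | COc1cc([C@H]2Oc3cc(C=O)ccc3O[C@@H]2CO)cc(OC)c1O
F3 | step 11 | 4-[(2R,3R)-6-{(E)-2-[3,5-bis(methoxymethoxy)phenyl]ethenyl}-2-(hydroxymethyl)-2,3-dihydro-1,4-benzodioxin-3-yl]-2,6-dimethoxyphenol | COc1cc([C@H]2Oc3cc(/C=C/c4cc(OCOC)cc(OCOC)c4)ccc3O[C@@H]2CO)cc(OC)c1O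
F4 | step 4 | (R)-trityl glycidyl ether, (2R)-2-[(triphenylmethoxy)methyl]oxirane | C1O[C@H]1COC(c2ccccc2)(c2ccccc2)c2ccccc2
F5 | step 4 | (2R)-1-[3,5-dimethoxy-4-(methoxymethoxy)phenyl]-3-(triphenylmethoxy)propan-2-ol | COCOc1c(OC)cc(C[C@@H](O)COC(c2ccccc2)(c2ccccc2)c2ccccc2)cc1OC
F6 | step 4 | 4-hydroxy-3-(methoxymethoxy)benzaldehyde | COCOc1cc(C=O)ccc1O
F7 | step 10 | 5-ethenyl-2-{[(2S)-1-hydroxy-3-(4-hydroxy-3,5-dimethoxyphenyl)propan-2-yl]oxy}phenol | C=Cc1ccc(O[C@@H](Cc2cc(OC)c(O)c(OC)c2)CO)c(O)c1
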